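**Retrosynthetic overview**
- The target consists of two trans-2-(4-hydroxyphenyl)-2,3-dihydrobenzofurans (ring O1–C2–C3–C3a–C7a, oxygen at C4, second substituent at C6) joined by the bond C3(upper unit)–C6'(lower unit). Each unit is the skeleton of (2S)-naringenin without its carbonyl carbon C4 (chromanone C5–O = benzofuran C4–O, C7 = C6, C2 = C2), with C2 and C2' both S; the route rests on this correspondence.
- Disconnections, last first: the eight O–Me bonds; the C6–vinyl bond (Heck, 2,4-dimethoxystyrene); C3–C6' and C3'–aryl (two decarboxylative arylations of one C3-carboxylic acid derivative, the lower unit entering as an aryl iodide made from its triflate).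
- Both halves come from one ester triflate, made by oxidative ring contraction of a protected naringenin 7-triflate: C4a shifts from C4 to C3 and C4 becomes the ester carbon.
- Ring order: the dihydrofuran ring is formed once, from the pyranone of naringenin, and used twice; no other ring is made. Both C3 centres are set trans under control of the C2 centres inherited from naringenin.

Key step: step 3

Assumption: the (2S)-naringenin used is enantiomerically pure; commercial material can be partly racemised, so its ee is checked and if necessary upgraded before step 1.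

**Route**

Step 1
Reactants: 1 (2S)-naringenin
Product: 2 (2S)-5-hydroxy-2-(4-hydroxyphenyl)-4-oxochroman-7-yl trifluoromethanesulfonate
Conditions: PhNTf2 (1.05 equiv), i-Pr2NEt (1.1 equiv), THF, 0 °C → rt
Reagents that add atoms: N-phenyl-bis(trifluoromethanesulfonimide), O=S(=O)(N(c1ccccc1)S(=O)(=O)C(F)(F)F)C(F)(F)F
Why: Chemoselective phenol O-triflation: the 7-OH, para to the C4 carbonyl, is the most acidic phenol (the 5-OH is chelated to the carbonyl, the 4'-OH is an ordinary phenol), so one equivalent of the mild triflyl donor with a hindered amine at 0 °C should sulfonylate only O7 without forming the 4'-phenoxide that would open the pyranone and racemise C2.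

Step 2
Reactants: 2 (2S)-5-hydroxy-2-(4-hydroxyphenyl)-4-oxochroman-7-yl trifluoromethanesulfonate
Product: 3 (2S)-5-methoxy-2-(4-methoxyphenyl)-4-oxochroman-7-yl trifluoromethanesulfonate
Conditions: MeI (excess), Ag2O, DMF, rt, dark
Reagents that add atoms: iodomethane, CI
Why: Purdie methylation (MeI/Ag2O): silver-assisted SN2 methylation of the 4'-OH and, in DMF, of the chelated 5-OH without a soluble strong base, so that retro-oxa-Michael opening to the chalcone, and with it racemisation of C2, should be avoided while the aryl triflate stays inert.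

Step 3
Reactants: 3 (2S)-5-methoxy-2-(4-methoxyphenyl)-4-oxochroman-7-yl trifluoromethanesulfonate
Product: 6 methyl (2S,3S)-4-methoxy-2-(4-methoxyphenyl)-6-(trifluoromethylsulfonyloxy)-2,3-dihydro-1-benzofuran-3-carboxylate (2,3-trans), via C4 methyl enol ether 4 (not isolated), via trans-3-iodanyl C4 dimethyl ketal 5 (not isolated)
Conditions: PhI(OAc)2 (1.2 equiv), HC(OMe)3, conc. H2SO4, 0 °C → rt; aq. NaHCO3 work-up
Reagents that add atoms: trimethyl orthoformate, COC(OC)OC; water, O (hydrolysis of the orthoester on work-up)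
Why: Acid and trimethyl orthoformate turn the C4 ketone into the methyl enol ether 4, whose C3 attacks iodine(III) on the face anti to the pseudo-equatorial C2 aryl group while C4 takes up methanol, giving the trans-3-iodanyl ketal 5; loss of iodobenzene from C3 is concerted with the 1,2-shift of the A-ring carbon C4a from C4 to C3 through a bridged phenonium-like transition state, and the dimethoxycarbenium ion left at C4 ends as the methyl ester. The closest known reaction type is the hypervalent-iodine (or thallium(III)) oxidative ring contraction of flavanones in trimethyl orthoformate to methyl trans-2-aryl-2,3-dihydrobenzofuran-3-carboxylates, a semipinacol-type 1,2-aryl shift. The dihydrofuran ring is closed not by a separate cyclisation but by this contraction: the C3–C3a bond forms by ipso attack of C4a on C3 (formally 3-exo-tet at C3, with inversion) while C4–C4a breaks. The new C3 stereocentre is controlled by C2: the iodanyl group sits trans to the aryl group, C4a enters anti to it, and the ester carbon is thereby left trans to the aryl group, which is also the thermodynamic arrangement of this epimerisable centre in the acidic medium. The step needs C4a to migrate in preference to the 4-methoxyphenyl group (isoflavone) and to loss of H2 (flavone); in the diequatorial trans-iodane the C4–C4a bond is antiperiplanar to C3–I whereas C2–aryl is gauche, the two methoxy groups on C4 push the shift, and O1 and the 5-methoxy group, both ortho to C4a, stabilise the bridged cation against the para-triflate. C2 is not touched and the medium stays acidic, so the (2S) centre should be kept.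

Step 4
Reactants: 6 methyl (2S,3S)-4-methoxy-2-(4-methoxyphenyl)-6-(trifluoromethylsulfonyloxy)-2,3-dihydro-1-benzofuran-3-carboxylate
Product: 7 (2S,3S)-4-methoxy-2-(4-methoxyphenyl)-6-(trifluoromethylsulfonyloxy)-2,3-dihydro-1-benzofuran-3-carboxylic acid
Conditions: Me3SnOH, ClCH2CH2Cl, 80 °C; 1 M HCl wash
Reagents that add atoms: trimethyltin hydroxide, C[Sn](C)(C)O
Why: Trimethyltin hydroxide ester hydrolysis: the neutral tin hydroxide cleaves the methyl ester by acyl–oxygen attack without forming an ester enolate, so E1cB opening of the β-aryloxy ester (loss of C2) and S–O cleavage of the aryl triflate should not occur, and the trans C3 centre is the stable one.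

Step 5
Reactants: 7 (2S,3S)-4-methoxy-2-(4-methoxyphenyl)-6-(trifluoromethylsulfonyloxy)-2,3-dihydro-1-benzofuran-3-carboxylic acid
Product: 8 1,3-dioxoisoindolin-2-yl (2S,3S)-4-methoxy-2-(4-methoxyphenyl)-6-(trifluoromethylsulfonyloxy)-2,3-dihydro-1-benzofuran-3-carboxylate
Conditions: N-hydroxyphthalimide, DIC, CH2Cl2, 0 °C → rt (no DMAP)
Reagents that add atoms: N-hydroxyphthalimide, O=C1c2ccccc2C(=O)N1O
Why: Carbodiimide esterification to the N-acyloxyphthalimide (redox-active ester); N-hydroxyphthalimide is acidic and nucleophilic enough to take the O-acylisourea without DMAP, which is left out to avoid ketene formation or β-elimination at the activated β-aryloxy ester.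

Step 6
Reactants: 8 1,3-dioxoisoindolin-2-yl (2S,3S)-4-methoxy-2-(4-methoxyphenyl)-6-(trifluoromethylsulfonyloxy)-2,3-dihydro-1-benzofuran-3-carboxylate; 9 1-iodo-3,5-dimethoxybenzene
Product: 10 (2S,3S)-3-(3,5-dimethoxyphenyl)-4-methoxy-2-(4-methoxyphenyl)-2,3-dihydro-1-benzofuran-6-yl trifluoromethanesulfonate (2,3-trans)
Conditions: NiBr2·glyme (10 mol%), 4,4'-di-tert-butyl-2,2'-bipyridine (10 mol%), Zn, DMA, rt
Reagents that add atoms: none
Why: Nickel-catalysed reductive decarboxylative cross-electrophile coupling of an N-acyloxyphthalimide with an aryl iodide: single-electron reduction fragments the ester to CO2, phthalimide and the benzylic C3 radical, which is captured by the arylnickel species formed selectively from the aryl iodide (the aryl triflate is far slower towards bipyridine-nickel(0)), and reductive elimination delivers the aryl group anti to the C2 aryl group, setting C3 trans (3S).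

Step 7
Reactants: 10 (2S,3S)-3-(3,5-dimethoxyphenyl)-4-methoxy-2-(4-methoxyphenyl)-2,3-dihydro-1-benzofuran-6-yl trifluoromethanesulfonate
Product: 11 [(2S,3S)-3-(3,5-dimethoxyphenyl)-4-methoxy-2-(4-methoxyphenyl)-2,3-dihydro-1-benzofuran-6-yl]trimethylstannane
Conditions: (Me3Sn)2, Pd(PPh3)4 (5 mol%), LiCl, 1,4-dioxane, 100 °C
Reagents that add atoms: hexamethylditin, C[Sn](C)(C)[Sn](C)(C)C
Why: Palladium-catalysed stannylation of an aryl triflate with a distannane (Stille-type; chloride converts the arylpalladium triflate for transmetalation), which turns the unreactive C6–O bond into a C–Sn bond without touching a stereocentre.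

Step 8
Reactants: 11 [(2S,3S)-3-(3,5-dimethoxyphenyl)-4-methoxy-2-(4-methoxyphenyl)-2,3-dihydro-1-benzofuran-6-yl]trimethylstannane
Product: 12 (2S,3S)-3-(3,5-dimethoxyphenyl)-6-iodo-4-methoxy-2-(4-methoxyphenyl)-2,3-dihydro-1-benzofuran
Conditions: I2 (1.05 equiv), CH2Cl2, 0 °C; aq. Na2S2O3/KF work-up
Reagents that add atoms: iodine, II
Why: ipso-Iododestannylation: the aryl C–Sn bond reacts with iodine far faster than the methoxylated rings undergo electrophilic substitution with uncatalysed I2 at 0 °C, so iodine should enter only at C6.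

Step 9
Reactants: 8 1,3-dioxoisoindolin-2-yl (2S,3S)-4-methoxy-2-(4-methoxyphenyl)-6-(trifluoromethylsulfonyloxy)-2,3-dihydro-1-benzofuran-3-carboxylate (1.5 equiv); 12 (2S,3S)-3-(3,5-dimethoxyphenyl)-6-iodo-4-methoxy-2-(4-methoxyphenyl)-2,3-dihydro-1-benzofuran
Product: 13 (2S,3S)-3-[(2S,3S)-3-(3,5-dimethoxyphenyl)-4-methoxy-2-(4-methoxyphenyl)-2,3-dihydro-1-benzofuran-6-yl]-4-methoxy-2-(4-methoxyphenyl)-2,3-dihydro-1-benzofuran-6-yl trifluoromethanesulfonate
Conditions: NiBr2·glyme (15 mol%), 4,4'-di-tert-butyl-2,2'-bipyridine (15 mol%), Zn, DMA, rt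
Reagents that add atoms: none
Why: The same nickel-catalysed reductive decarboxylative arylation as in step 6: the C3 radical from 8 is arylated by the arylnickel species from iodide 12 (again preferred over the triflate of 8), and the bulky aryl group is delivered anti to the C2 aryl group, which sets C3 of the upper unit trans (3S) and forms the C3–C6' bond between the halves.

Step 10
Reactants: 13 (2S,3S)-3-[(2S,3S)-3-(3,5-dimethoxyphenyl)-4-methoxy-2-(4-methoxyphenyl)-2,3-dihydro-1-benzofuran-6-yl]-4-methoxy-2-(4-methoxyphenyl)-2,3-dihydro-1-benzofuran-6-yl trifluoromethanesulfonate; 14 2,4-dimethoxystyrene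
Product: 15 (2S,3S)-3-[(2S,3S)-3-(3,5-dimethoxyphenyl)-4-methoxy-2-(4-methoxyphenyl)-2,3-dihydro-1-benzofuran-6-yl]-6-[(E)-2-(2,4-dimethoxyphenyl)ethenyl]-4-methoxy-2-(4-methoxyphenyl)-2,3-dihydro-1-benzofuran (octamethyl ether of the target)
Conditions: PdCl2(PPh3)2 (10 mol%), LiCl, Et3N, DMF, 90 °C
Reagents that add atoms: none
Why: Mizoroki–Heck reaction of the aryl triflate with the styrene under chloride-assisted neutral-pathway conditions, which favour β-arylation and, after syn β-hydride elimination, the (E)-stilbene; the doubly benzylic C3–H centres are not acidic enough for triethylamine to epimerise.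

Step 11
Reactants: 15 octamethyl ether of the target
Product: 16 CNP0186204.1, (2S,3S)-3-[(2S,3S)-3-(3,5-dihydroxyphenyl)-4-hydroxy-2-(4-hydroxyphenyl)-2,3-dihydro-1-benzofuran-6-yl]-6-[(E)-2-(2,4-dihydroxyphenyl)ethenyl]-2-(4-hydroxyphenyl)-2,3-dihydro-1-benzofuran-4-ol
Conditions: BBr3 (excess), CH2Cl2, −78 °C → rt; quench with MeOH then H2O at −78 → 0 °C
Reagents that add atoms: none
Why: Lewis-acid cleavage of aryl methyl ethers with BBr3 (bromide attacks the methyl group of each O–B complex), run and quenched cold so that the stilbene and the benzylic C2–O bonds survive; a C2–O bond that ionises reversibly should reclose trans because C3 stays fixed.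

**Compound list**

1 | (2S)-naringenin | O=C1C[C@@H](c2ccc(O)cc2)Oc2cc(O)cc(O)c12 | starting material
2 | (2S)-5-hydroxy-2-(4-hydroxyphenyl)-4-oxochroman-7-yl trifluoromethanesulfonate | O=C1C[C@@H](c2ccc(O)cc2)Oc2cc(OS(=O)(=O)C(F)(F)F)cc(O)c12 | intermediate
3 | (2S)-5-methoxy-2-(4-methoxyphenyl)-4-oxochroman-7-yl trifluoromethanesulfonate (key-step precursor) | O=C1C[C@@H](c2ccc(OC)cc2)Oc2cc(OS(=O)(=O)C(F)(F)F)cc(OC)c12 | intermediate
4 | (2S)-4,5-dimethoxy-2-(4-methoxyphenyl)-2H-chromen-7-yl trifluoromethanesulfonate (C4 methyl enol ether, in equilibrium with the dimethyl ketal; not isolated) | COC1=C[C@@H](c2ccc(OC)cc2)Oc2cc(OS(=O)(=O)C(F)(F)F)cc(OC)c12 | intermediate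
5 | (2R,3R)-3-[acetoxy(phenyl)-λ3-iodanyl]-4,4,5-trimethoxy-2-(4-methoxyphenyl)chroman-7-yl trifluoromethanesulfonate (2,3-trans; C2 unchanged in space, descriptor R only because C3 now carries iodine; not isolated) | COC1(OC)[C@H](I(OC(C)=O)c2ccccc2)[C@@H](c2ccc(OC)cc2)Oc2cc(OS(=O)(=O)C(F)(F)F)cc(OC)c12 | intermediate
6 | methyl (2S,3S)-4-methoxy-2-(4-methoxyphenyl)-6-(trifluoromethylsulfonyloxy)-2,3-dihydro-1-benzofuran-3-carboxylate (trans; key-step product) | COc1ccc([C@H]2Oc3cc(OS(=O)(=O)C(F)(F)F)cc(OC)c3[C@@H]2C(=O)OC)cc1 | intermediate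
7 | (2S,3S)-4-methoxy-2-(4-methoxyphenyl)-6-(trifluoromethylsulfonyloxy)-2,3-dihydro-1-benzofuran-3-carboxylic acid | COc1ccc([C@H]2Oc3cc(OS(=O)(=O)C(F)(F)F)cc(OC)c3[C@@H]2C(=O)O)cc1 | intermediate
8 | 1,3-dioxoisoindolin-2-yl (2S,3S)-4-methoxy-2-(4-methoxyphenyl)-6-(trifluoromethylsulfonyloxy)-2,3-dihydro-1-benzofuran-3-carboxylate | COc1ccc([C@H]2Oc3cc(OS(=O)(=O)C(F)(F)F)cc(OC)c3[C@@H]2C(=O)ON2C(=O)c3ccccc3C2=O)cc1 | intermediate
9 | 1-iodo-3,5-dimethoxybenzene | COc1cc(I)cc(OC)c1 | starting material
10 | (2S,3S)-3-(3,5-dimethoxyphenyl)-4-methoxy-2-(4-methoxyphenyl)-2,3-dihydro-1-benzofuran-6-yl trifluoromethanesulfonate (trans) | COc1ccc([C@H]2Oc3cc(OS(=O)(=O)C(F)(F)F)cc(OC)c3[C@@H]2c2cc(OC)cc(OC)c2)cc1 | intermediate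
11 | [(2S,3S)-3-(3,5-dimethoxyphenyl)-4-methoxy-2-(4-methoxyphenyl)-2,3-dihydro-1-benzofuran-6-yl]trimethylstannane | COc1ccc([C@H]2Oc3cc([Sn](C)(C)C)cc(OC)c3[C@@H]2c2cc(OC)cc(OC)c2)cc1 | intermediate
12 | (2S,3S)-3-(3,5-dimethoxyphenyl)-6-iodo-4-methoxy-2-(4-methoxyphenyl)-2,3-dihydro-1-benzofuran | COc1ccc([C@H]2Oc3cc(I)cc(OC)c3[C@@H]2c2cc(OC)cc(OC)c2)cc1 | intermediate
13 | (2S,3S)-3-[(2S,3S)-3-(3,5-dimethoxyphenyl)-4-methoxy-2-(4-methoxyphenyl)-2,3-dihydro-1-benzofuran-6-yl]-4-methoxy-2-(4-methoxyphenyl)-2,3-dihydro-1-benzofuran-6-yl trifluoromethanesulfonate | COc1ccc([C@H]2Oc3cc(OS(=O)(=O)C(F)(F)F)cc(OC)c3[C@@H]2c2cc(OC)c3c(c2)O[C@H](c2ccc(OC)cc2)[C@H]3c2cc(OC)cc(OC)c2)cc1 | intermediate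
14 | 2,4-dimethoxystyrene | C=Cc1ccc(OC)cc1OC | starting material
15 | octamethyl ether of the target (E-stilbene, all four ring centres S, both rings trans) | COc1ccc([C@H]2Oc3cc(/C=C/c4ccc(OC)cc4OC)cc(OC)c3[C@@H]2c2cc(OC)c3c(c2)O[C@H](c2ccc(OC)cc2)[C@H]3c2cc(OC)cc(OC)c2)cc1 | intermediate
16 | CNP0186204.1 | Oc1ccc([C@H]2Oc3cc(/C=C/c4ccc(O)cc4O)cc(O)c3[C@@H]2c2cc(O)c3c(c2)O[C@H](c2ccc(O)cc2)[C@H]3c2cc(O)cc(O)c2)cc1 | target

**Totals**

Total step count: 11. Longest linear sequence: 11 steps (1 → 16; the route is linear, and ester 8 enters twice, in steps 6 and 9).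

**Steps most likely to fail**

1. Step 3 (key step). What may go wrong:
- migration of the 4-methoxyphenyl group from C2 to C3 (isoflavone formation) instead of the triflate-deactivated A-ring carbon;
- loss of H2 to the flavone;
- methanol capture at C3 without rearrangement;
- slow ketalisation of the ketone next to the 5-methoxy group;
- iodonium formation on an anisole ring.

Fallback (Wolff ring contraction, the same bond change by a carbene pathway), from 3. Condensation with N,N-dimethylformamide dimethyl acetal (toluene, 90 °C) should give the enaminone (2R,E)-3-[(dimethylamino)methylidene]-5-methoxy-2-(4-methoxyphenyl)-4-oxochroman-7-yl trifluoromethanesulfonate F1 (C2 unchanged in space). Regitz-type deformylative diazo transfer with tosyl azide should give the diazoketone (2R)-3-diazo-5-methoxy-2-(4-methoxyphenyl)-4-oxochroman-7-yl trifluoromethanesulfonate F2. Irradiation (about 350 nm) in methanol triggers the Wolff rearrangement, in which C4a again migrates from C4 to C3 and the ketene is trapped as the methyl ester. Brief acid-catalysed equilibration of the α-centre (cat. H2SO4, MeOH) should leave the trans ester, so the sequence returns to the route at 6.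

2. Step 9. What may go wrong:
- homodimerisation or reduction of the hindered benzylic radical before it meets the arylnickel species;
- zinc-driven homocoupling of the aryl iodide;
- opening of the radical by β-scission of the C2–O1 bond;
- incomplete trans selectivity.

Fallback: the free acid 7 and iodide 12 are coupled by iridium/nickel metallaphotoredox decarboxylative arylation (Ir[dF(CF3)ppy]2(dtbbpy)PF6, NiCl2·glyme, dtbbpy, Cs2CO3, DMF, blue light, rt). The carboxylate is oxidised slowly to the same C3 radical, without a metal reductant and without the activated ester. The fallback sets out from 7 and 12 and returns to the route at 13 without new intermediates.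

3. Step 11. What may go wrong:
- incomplete eightfold ether cleavage;
- acid-induced loss of the electron-rich stilbene (HBr addition, E/Z isomerisation, cationic cyclisation or oligomerisation), possibly with ionisation of a C2–O bond.

Fallback: the order of deprotection and olefination is reversed, so that no alkene is present when the Lewis acid acts.
- From 13, BBr3 (CH2Cl2, −78 °C → rt; the aryl triflate is stable) should give the hexaphenol (2S,3S)-3-[(2S,3S)-3-(3,5-dihydroxyphenyl)-4-hydroxy-2-(4-hydroxyphenyl)-2,3-dihydro-1-benzofuran-6-yl]-4-hydroxy-2-(4-hydroxyphenyl)-2,3-dihydro-1-benzofuran-6-yl trifluoromethanesulfonate F3.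
- Ac2O/pyridine converts it into its hexaacetate F4.
- The olefin partner is made from commercial 2,4-dihydroxybenzaldehyde: acetylation to 4-formyl-1,3-phenylene diacetate F5, then Wittig methylenation (Ph3P=CH2, THF, −78 °C) to 4-ethenyl-1,3-phenylene diacetate F6.
- Heck coupling of F4 with F6 under the conditions of step 10 should give the octaacetate of the target F7.
- Mild methanolysis (cat. K2CO3, degassed MeOH, 0 °C) returns to the route at 16.

**Further compounds**

F1 | step 3 | (2R,E)-3-[(dimethylamino)methylidene]-5-methoxy-2-(4-methoxyphenyl)-4-oxochroman-7-yl trifluoromethanesulfonate | CN(C)/C=C1\[C@@H](c2ccc(OC)cc2)Oc2cc(OS(=O)(=O)C(F)(F)F)cc(OC)c2C1=O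
F2 | step 3 | (2R)-3-diazo-5-methoxy-2-(4-methoxyphenyl)-4-oxochroman-7-yl trifluoromethanesulfonate | O=C1C(=[N+]=[N-])[C@@H](c2ccc(OC)cc2)Oc2cc(OS(=O)(=O)C(F)(F)F)cc(OC)c12
F0 | step 9 | none | none
F3 | step 11 | (2S,3S)-3-[(2S,3S)-3-(3,5-dihydroxyphenyl)-4-hydroxy-2-(4-hydroxyphenyl)-2,3-dihydro-1-benzofuran-6-yl]-4-hydroxy-2-(4-hydroxyphenyl)-2,3-dihydro-1-benzofuran-6-yl trifluoromethanesulfonate | Oc1ccc([C@H]2Oc3cc(OS(=O)(=O)C(F)(F)F)cc(O)c3[C@@H]2c2cc(O)c3c(c2)O[C@H](c2ccc(O)cc2)[C@H]3c2cc(O)cc(O)c2)cc1
F4 | step 11 | hexaacetate of F3 | CC(=O)Oc1ccc([C@H]2Oc3cc(OS(=O)(=O)C(F)(F)F)cc(OC(C)=O)c3[C@@H]2c2cc(OC(C)=O)c3c(c2)O[C@H](c2ccc(OC(C)=O)cc2)[C@H]3c2cc(OC(C)=O)cc(OC(C)=O)c2)cc1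
F5 | step 11 | 4-formyl-1,3-phenylene diacetate | CC(=O)Oc1ccc(C=O)c(OC(C)=O)c1
F6 | step 11 | 4-ethenyl-1,3-phenylene diacetate (2,4-diacetoxystyrene) | C=Cc1ccc(OC(C)=O)cc1OC(C)=O
F7 | step 11 | octaacetate of the target | CC(=O)Oc1ccc([C@H]2Oc3cc(/C=C/c4ccc(OC(C)=O)cc4OC(C)=O)cc(OC(C)=O)c3[C@@H]2c2cc(OC(C)=O)c3c(c2)O[C@H](c2ccc(OC(C)=O)cc2)[C@H]3c2cc(OC(C)=O)cc(OC(C)=O)c2)cc1
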